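Should I stop at 40 min (flask eta) or leave the same charge until 80 min (flask gamma), if I want target ahead of substrate? Free catalyst turns substrate into target, isomer of the product appears beside it, and the gas starts with none in solution.

in all of them: gas 8.1 mM (held)

| run | substrate | free catalyst | remark | time |
|---|---|---|---|---|
| spring | 0.050 M | 0.21 mM | run made earlier |  |
| dawn | 0.050 M | 0.48 mM | run made earlier |  |
| autumn | 0.075 M | 0.32 mM | run made earlier |  |
| eta | 0.050 M | 0.32 mM |  | 40 min |
| gamma | 0.050 M | 0.32 mM |  | 80 min |

| run | time / min | substrate / % | isomer of the product / % | catalyst intermediate D / % | target / % |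
|---|---|---|---|---|---|
| spring | 3.00 | 98 | 0 | 1 | 0 |
| spring | 8.00 | 96 | 0 | 0 | 1 |
| spring | 15.0 | 91 | 1 | 2 | 11 |
| spring | 40.0 | 72 | 4 | 0 | 21 |
| dawn | 3.00 | 97 | 0 | 0 | 2 |
| dawn | 8.00 | 96 | 0 | 0 | 4 |
| dawn | 15.0 | 86 | 0 | 0 | 12 |
| dawn | 40.0 | 58 | 9 | 1 | 29 |
| autumn | 10.0 | 96 | 0 | 1 | 3 |
| autumn | 20.0 | 89 | 0 | 0 | 11 |
| autumn | 30.0 | 84 | 2 | 0 | 15 |
| autumn | 40.0 | 76 | 3 | 0 | 19 |

(scatter of a reading: 1.5 percentage points)

- which of these there is most of at the end, counted by the substrate in it, eta (substrate / target / catalyst intermediate D / isomer of the product)
- which of these there is most of at the end, counted by the substrate in it, gamma (substrate / target / catalyst intermediate D / isomer of the product)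
- final amount of the leader among these, as a percentage of the substrate charged, in eta
- final amount of the leader among these, as a percentage of the substrate charged, in gamma

- at the start none of the gas is in solution

I count turnovers. The turnover count (the turnover number) is the substrate used per free catalyst charged, and the autumn run, which has eta's catalyst charge, reads 56.2 at 40.0 min; the scatter of one reading is worth 3.52 turnovers there. At that time the spring run reads 66.7 and the dawn run 43.8, so the count is lower in dawn, with more catalyst. Autumn's count lies between them, though autumn has more substrate than eta, so I carry it unchanged to eta.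

In eta one turnover uses 0.640% of the charge, so my count uses 36.0% and leaves 64.0% substrate. Autumn's late pace, counted in turnovers, is 1.52 /min, and holding it to gamma's time I reckon 117 turnovers, 75.0% used and 25.0% substrate left. With dawn's isomer share of 23.7%, read at 40.0 min, I reckon target in gamma near 57.2%, more than the substrate I reckon left. So I run gamma to the later time.

The forecast is close to me on eta's substrate and lower than me on gamma's target: substrate leads eta at 66%, target leads gamma at 45%, with the ground that “the rate is roughly zero order in substrate”.

The simulation gives substrate leading eta at 65.9% and target leading gamma at 51.8%.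

    coupling partner + free catalyst ⇌ catalyst intermediate A (K = 93.0 /M, k = 1100 /M/min)
    catalyst intermediate A → catalyst intermediate B (k = 44.0 /min)
    catalyst intermediate B → by-product + catalyst intermediate C (k = 5.60 /min)
    substrate + catalyst intermediate C → catalyst intermediate D (k = 1400 /M/min)
    catalyst intermediate D → free catalyst + target (k = 15.0 /min)
    gas ⇌ coupling partner, rate k6*(csat - [coupling partner]) (kL = 0.0910 /min)
    target + free catalyst ⇌ isomer of the product + free catalyst, rate k7*[free catalyst]*[target] forward; the back reaction follows from the equilibrium constant (K = 1.80, k = 57.0 /M/min)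

Eta's substrate reads back as 53.4 turnovers against my 56.2, and gamma's as 111 against my 117. The neighbouring flask is eta with 1.9 × 10⁻⁴ M of free catalyst, so one turnover there uses 0.380% of the charge, and my 56.2 turnovers leave 78.6% substrate. The neighbouring flask holds 75.8% substrate at 40.0 min, which is 63.8 turnovers, more than eta's 53.4.

The earlier runs and the new flask come from a simulation for substances that don't exist.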